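**The question.** Follow one small loss. You charge starting material carrying a trace of protic impurity, and you want the ring at the end of each run.

    2 starting material → open dimer (k1 = 2.20 M⁻¹ s⁻¹)
    starting material + open dimer → open trimer (k2 = 53.0 M⁻¹ s⁻¹)
    starting material → ring (k3 = 0.0626 s⁻¹)
    starting material ⇌ dormant form (K4 = 0.366, k4 = 0.110 s⁻¹)
    starting material + protic impurity → quenched substrate (k5 = 59.5 M⁻¹ s⁻¹)

| flask | starting material | protic impurity | time |
|---|---|---|---|
| autumn | 0.010 M | 0.120 mM | 40 s |
| dusk | 0.010 M | 0.300 mM | 40 s |
| summer | 0.010 M | 1.00 mM | 40 s |

- percent here means starting material units held: one open dimer counts as two
- percent here means starting material units held: one open trimer counts as three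
- two of one species on the left: rate k times its square, two consumed each time
- "hardly changes" means that all values lie within two and a half points (for a concentration: within two and a half percent of the largest)
- run time (autumn): 40 s

- amount of ring at the end, in percent of the starting material charged for autumn, dusk, summer, in this order
- the shape of the row from first to last (falls, then rises / falls all the way / rises, then falls / hardly changes / rises all the way)

**The tax.** Starting material far outweighs the protic impurity, so the impurity decays pseudo-first-order, with a half-life of 1.16 s at the charged [starting material]. In autumn the same step would need 97 s to halve the starting material, far longer. So treat the impurity as a correction: it removes its own amount of starting material at the outset. That tax is 1.20% of the charge in autumn, 3.00% in dusk and 10.0% in summer.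

**The price.** What does a point of charge cost in ring? Open dimer reacts with a constant of 53.0 M⁻¹ s⁻¹, far above the 2.20 M⁻¹ s⁻¹ that forms it, so it goes on about as fast as it forms, and each turn takes 3 units of starting material. At 0.010 M, ring therefore draws 0.0626 s⁻¹ against 0.0660 s⁻¹ for the oligomers. Ring's share of that flow is 0.487. This share is the exchange rate: points of ring lost per point of charge taken. I reckon it at the charged concentration: a smaller charge starts lower on the same path, and the stretch it lacks is the top. The dormant form holds starting material back and returns it, but both routes draw on free [starting material], so their ratio at a given [starting material] stands.

**My reckoning.** The tax rises along the row, so ring falls at each step, and summer should stand 4.3 percentage points below autumn. This reckons a difference between flasks, and I give no level at 40 s.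

**The forecast.** It gives 66%, 65% and 61.5%, a row that falls all the way, and says the yield “drops only about half a point per percent of charge lost”. Its drop from autumn to summer is 4.5 points, and unlike my reckoning it commits to levels.

**The result.** The flasks give 63.1%, 62.2% and 58.4%, a row that falls all the way, and the forecast holds within its margin. The impurity's half-life of 1.16 s is shorter than the 9.26 s by which autumn has made half of its ring. Summer holds 9.96% of quenched substrate at 40.0 s, and its ring stands 4.7 points below autumn, against 4.3 points reckoned. On dusk, the exchange rate of 0.487 gives 0.88 points below autumn, and dusk stands 0.9 points below.

The constants used here are invented; the result is computed.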